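Both bicyclic halves are cut from (S)-Wieland–Miescher ketone, whose enone ring serves only as a temporary ring, and are joined at C11–C12 by a B-alkyl Suzuki coupling. Everything rests on closing ring A (oxepane O1–C2–C3–C4–C5–C6–C7) at C3–C4 by a Dieckmann condensation: the C4 enolate of a propanoate on quaternary C6 attacks the ester carbon C3 of a 2-alkoxy-2-methylpropanoate on O1. The step exploits the gem-dimethyl carbon C2 next to C3 (no α-hydrogen, so only one Claisen direction exists) and the trans-diequatorial C7–O1 and C6–C5 bonds on ring B. The precursor is an acyclic diester on a cyclohexenyl triflate; decarboxylation then leaves the C3 ketone.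

Key step: step 5

Remark on locants and assumptions: ring A = O1, C2 (CMe2), C3, C4, C5, C6 (C–CH3), C7 (CH–O); ring B = C6–C11 (C10 carries the exocyclic CH2, C11 the side chain); linker C12–C13; ring C = C14 (carbinol), C15 (CH–CH3), C16, C17, C18 (CH–O), C19 (C–CH3); ring D = C18, O, C23 (CMe2), C22 (C=O), C21, C20, C19. Compound 6 serves both halves: its atoms carry ring A/B locants in steps 4–8 and ring C/D locants in steps 9–14. (S)-Wieland–Miescher ketone is assumed to be bought enantiopure.

**Step 1**
Reactants: 1 (S)-Wieland–Miescher ketone; 2 2-hydroxy-2-methylpropanoic acid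
Product: 3 spiro-dioxolanone at the saturated carbonyl carbon (C7)
Conditions: TsOH·H2O (cat.), toluene, reflux, Dean–Stark
Reagents that add atoms: none
Why: Acid-catalysed condensation of an α-hydroxy acid with a ketone to a 1,3-dioxolan-4-one should occur at the saturated carbonyl, as ketalisation of this dione does, because the enone carbonyl is deactivated by conjugation; the spiro centre forms as an epimer mixture that step 2 erases.

**Step 2**
Reactants: 3 spiro-dioxolanone
Product: 4 ether acid enone
Conditions: Et3SiH, TiCl4, CH2Cl2, −78 °C; aqueous work-up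
Reagents that add atoms: none
Why: TiCl4 ionises the acyloxy C7–O bond to the C7 oxocarbenium ion and Et3SiH delivers hydride axially, anti to the angular C6 methyl, which sets C7 (S) with O1 cis to that methyl and gives the hindered tertiary ether acid directly (ionic hydrogenation, reductive opening of a 1,3-dioxolan-4-one).

**Step 3**
Reactants: 4 ether acid enone
Product: 6 keto diester, via keto diacid 5 (not isolated)
Conditions: O3, CH2Cl2/MeOH, −78 °C; then H2O2, HCO2H, 40 °C; then Me3SiCHN2, toluene/MeOH, 0 °C
Reagents that add atoms: ozone ([O-][O+]=O); hydrogen peroxide (OO); (trimethylsilyl)diazomethane (C[Si](C)(C)C=[N+]=[N-])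
Why: Ozonolysis with oxidative work-up cleaves the enone C=C to the ring ketone and, after loss of the former α-carbon as formic acid, the propanoic acid on the quaternary carbon (the classical cleavage of cyclic enones to keto acids), and both acids are then methylated.

**Step 4**
Reactants: 6 keto diester
Product: 7 enol triflate diester
Conditions: KN(SiMe3)2, THF, −78 °C, in the presence of PhNTf2; then 0 °C
Reagents that add atoms: N-phenylbis(trifluoromethanesulfonimide) (O=S(=O)(N(c1ccccc1)S(=O)(=O)C(F)(F)F)C(F)(F)F)
Why: The ketone is the most acidic site and can enolise only towards C10 because C6 is quaternary, so kinetic enolate O-triflation gives one enol triflate, which masks the ketone against Claisen reactions and is the later coupling handle.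

**Step 5**
Reactants: 7 enol triflate diester
Product: 8 ring A/B β-keto ester
Conditions: LiN(SiMe3)2 (2.5 equiv), THF (0.01 M), −78 to 0 °C; AcOH quench
Reagents that add atoms: none
Why: LiN(SiMe3)2 reversibly deprotonates the only enolisable ester position, C4 of the propanoate, the enolate adds to the ester carbonyl C3 of the 2-alkoxy-2-methylpropanoate, and loss of methoxide gives the β-keto ester, whose deprotonation at C4 pulls the equilibrium to the ring. This is a Dieckmann condensation, the closest known case being base-mediated cyclisation of ether-linked diesters to 3-oxo-oxepane-4-carboxylates. Ring A closes in a 7-exo-trig mode by formation of C3–C4. No stereocentre of the target is created (C4 of 8 is an epimeric, enolisable centre removed in step 6), and C6 and C7 are not α to a carbonyl and cannot epimerise. The step needs regioselectivity for one Claisen direction and chemoselectivity over intermolecular condensation and over the C11 carbonyl. C3 sits on the fully substituted C2 and cannot enolise, the ketone is masked as the enol triflate, and the gauche trans-diequatorial C7–O1 and C6–C5 bonds, the C2 gem-dimethyl group and high dilution favour the seven-membered closure.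

**Step 6**
Reactants: 8 ring A/B β-keto ester
Product: 9 ring A/B ketone
Conditions: LiCl, DMSO, H2O, 130 °C
Reagents that add atoms: none
Why: Krapcho dealkoxycarbonylation (chloride demethylates the ester and the β-keto carboxylate loses CO2) runs under near-neutral conditions that the enol triflate and the ether should tolerate.

**Step 7**
Reactants: 9 ring A/B ketone
Product: 10 (3R)-alcohol
Conditions: (S)-2-methyl-CBS-oxazaborolidine (20 mol %), BH3·SMe2, THF, −20 °C; MeOH quench
Reagents that add atoms: none
Why: In the Corey–Bakshi–Shibata reduction the (S)-oxazaborolidine differentiates the fully substituted C2 (large) from the C4 methylene (small) and should deliver hydride under reagent control to give the (3R)-alcohol, OH cis to the C6 methyl.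

**Step 8**
Reactants: 10 (3R)-alcohol
Product: 11 (3R)-acetate, the ring A/B fragment
Conditions: Ac2O, pyridine, DMAP (cat.), CH2Cl2, rt
Reagents that add atoms: acetic anhydride (CC(=O)OC(C)=O)
Why: DMAP-catalysed acylation esterifies the hindered secondary alcohol without touching the enol triflate.

**Step 9**
Reactants: 6 keto diester
Product: 12 C15-methyl keto diester
Conditions: LiN(SiMe3)2, THF, −78 °C; MeI, DMPU, −78 to −30 °C
Reagents that add atoms: iodomethane (CI)
Why: The kinetic ketone enolate forms only towards C15 (C19 is quaternary) and is alkylated anti to the axial C19 methyl, giving the equatorial (15S) methyl, which is also the thermodynamic epimer; the low temperature keeps the enolate from acylating the esters.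

**Step 10**
Reactants: 12 C15-methyl keto diester
Product: 13 C14-methylidene diester
Conditions: Zn, CH2Br2, TiCl4, THF/CH2Cl2, 0 °C to rt
Reagents that add atoms: dibromomethane (BrCBr)
Why: Takai–Lombardo methylenation is non-basic, so C15 does not epimerise, and the zinc–titanium methylene reagent attacks the ketone but not the two esters; the alkene also masks C14 for step 11.

**Step 11**
Reactants: 13 C14-methylidene diester
Product: 15 ring C/D ketone, via ring D β-keto ester 14 (not isolated)
Conditions: KOt-Bu, THF (high dilution), 0 °C to rt; AcOH; solvent exchange; LiCl, DMSO, H2O, 140 °C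
Reagents that add atoms: none
Why: The same Dieckmann condensation as in step 5 (C21 enolate onto the non-enolisable C22 ester, ring D closed at C21–C22) is followed on the crude β-keto ester by Krapcho dealkoxycarbonylation.

**Step 12**
Reactants: 15 ring C/D ketone
Product: 16 C22 dioxolane
Conditions: Me3SiOCH2CH2OSiMe3, Me3SiOTf (cat.), CH2Cl2, −78 to −20 °C; pyridine quench
Reagents that add atoms: 1,2-bis(trimethylsilyloxy)ethane (C[Si](C)(C)OCCO[Si](C)(C)C)
Why: Silyl-triflate-catalysed ketalisation with the bis-silyl ether protects the C22 ketone under aprotic, cold conditions that should not isomerise the exocyclic alkene.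

**Step 13**
Reactants: 16 C22 dioxolane
Product: 17 C14 spiro-epoxide
Conditions: mCPBA, NaHCO3, CH2Cl2, 0 °C
Reagents that add atoms: 3-chloroperbenzoic acid (OOC(=O)c1cccc(Cl)c1)
Why: Prilezhaev epoxidation should occur on the α face, anti to the axial C19 methyl that flanks the alkene, so the epoxide oxygen becomes axial at C14 as required for the tertiary alcohol.

**Step 14**
Reactants: 17 C14 spiro-epoxide
Product: 18 vinyl carbinol, the ring C/D fragment
Conditions: Me3S+ I− (3 equiv), n-BuLi (3 equiv), THF, −10 °C to rt
Reagents that add atoms: trimethylsulfonium iodide (C[S+](C)C.[I-])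
Why: Dimethylsulfonium methylide opens the epoxide at its CH2 group (C13) and the γ-oxido sulfonium salt eliminates Me2S to the one-carbon-homologated allylic alcohol; C14 is not touched and keeps its configuration.

**Step 15**
Reactants: 18 vinyl carbinol; 11 (3R)-acetate enol triflate
Product: 20 coupled C10=C11 alkene, via B-alkyl-9-BBN adduct 19 (not isolated)
Conditions: 9-BBN (2.5 equiv), THF, rt; then 11, Pd(dppf)Cl2 (10 mol %), AsPh3, K3PO4 (aq), DMF, rt
Reagents that add atoms: none
Why: 9-BBN hydroborates the terminal vinyl group at C12 and the B-alkyl Suzuki–Miyaura coupling with the enol triflate forms the C11–C12 bond under conditions mild enough for the acetate and the ketal.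

**Step 16**
Reactants: 20 coupled C10=C11 alkene
Product: 22 C10 alcohol, via C10 alkylborane 21 (not isolated)
Conditions: BH3·SMe2, THF, 0 °C to rt; then NaOAc (aq), H2O2, 0 °C to rt
Reagents that add atoms: hydrogen peroxide (OO)
Why: Hydroboration places boron on C10 and hydrogen on C11 from the α face, anti to the axial C6 methyl, which sets C11 with H α and the side chain equatorial as in the target, and the buffered oxidation keeps the acetate.

**Step 17**
Reactants: 22 C10 alcohol
Product: 23 C10 ketone
Conditions: Dess–Martin periodinane, NaHCO3, CH2Cl2, rt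
Reagents that add atoms: none
Why: Dess–Martin oxidation converts the only secondary alcohol to the ketone (the tertiary C14 alcohol is inert), and the now epimerisable C11 already carries the thermodynamically preferred equatorial side chain.

**Step 18**
Reactants: 23 C10 ketone
Product: 24 C10-methylidene ketal
Conditions: Zn, CH2Br2, TiCl4, THF/CH2Cl2, 0 °C to rt
Reagents that add atoms: dibromomethane (BrCBr)
Why: Takai–Lombardo methylenation installs the exocyclic methylene without base, so C11 does not epimerise, and it leaves the acetate, the ketal and the tertiary alcohol intact.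

**Step 19**
Reactants: 24 C10-methylidene ketal
Product: 25 target
Conditions: PPTS, acetone/H2O, 50 °C
Reagents that add atoms: water (O)
Why: Mild acid-catalysed ketal hydrolysis should free the C22 ketone without isomerising the exocyclic alkene, dehydrating the tertiary alcohol or cleaving the acetate.

**Compound list**

1 | (S)-(+)-Wieland–Miescher ketone, (8aS)-8a-methyl-3,4,8,8a-tetrahydronaphthalene-1,6(2H,7H)-dione | O=C1CCCC2=CC(=O)CC[C@]12C | starting material
2 | 2-hydroxy-2-methylpropanoic acid | CC(C)(O)C(=O)O | starting material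
3 | 5,5-dimethyl-1,3-dioxolan-4-one spiro-fused through its C2 to the saturated carbonyl carbon of 1 (quaternary carbon S; both spiro epimers) | CC1(C)OC2(CCCC3=CC(=O)CC[C@]23C)OC1=O | intermediate
4 | 2-methyl-2-{[(4aS,5S)-4a-methyl-2-oxo-2,3,4,4a,5,6,7,8-octahydronaphthalen-5-yl]oxy}propanoic acid (ether oxygen cis to the angular methyl) | OC(=O)C(C)(C)O[C@H]1CCCC2=CC(=O)CC[C@]12C | intermediate
5 | 3-[(1R,2S)-2-(2-carboxypropan-2-yloxy)-1-methyl-6-oxocyclohexyl]propanoic acid | O=C1CCC[C@H](OC(C)(C)C(=O)O)[C@@]1(C)CCC(=O)O | intermediate (not isolated)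
6 | methyl 3-[(1R,2S)-2-[(1-methoxy-2-methyl-1-oxopropan-2-yl)oxy]-1-methyl-6-oxocyclohexyl]propanoate | O=C1CCC[C@H](OC(C)(C)C(=O)OC)[C@@]1(C)CCC(=O)OC | intermediate
7 | methyl 3-[(1R,6S)-6-[(1-methoxy-2-methyl-1-oxopropan-2-yl)oxy]-1-methyl-2-(trifluoromethylsulfonyloxy)cyclohex-2-en-1-yl]propanoate | C1C[C@H](OC(C)(C)C(=O)OC)[C@@](C)(CCC(=O)OC)C(OS(=O)(=O)C(F)(F)F)=C1 | intermediate
8 | ring A/B β-keto ester: trans-fused 2,2-dimethyl-3-oxo-oxepane-4-carboxylic acid methyl ester (C4 epimers and enol) with C6 methyl and C10=C11 enol triflate, (6R,7S) | C1C[C@@H]2OC(C)(C)C(=O)C(C(=O)OC)C[C@@]2(C)C(OS(=O)(=O)C(F)(F)F)=C1 | intermediate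
9 | ring A/B ketone: trans-fused 2,2-dimethyloxepan-3-one with C6 methyl and C10=C11 enol triflate, (6R,7S) | C1C[C@@H]2OC(C)(C)C(=O)CC[C@@]2(C)C(OS(=O)(=O)C(F)(F)F)=C1 | intermediate
10 | (3R,6R,7S)-3-alcohol of 9 (OH cis to the C6 methyl) | C1C[C@@H]2OC(C)(C)[C@H](O)CC[C@@]2(C)C(OS(=O)(=O)C(F)(F)F)=C1 | intermediate
11 | (3R,6R,7S)-3-acetate of 10, ring A/B fragment | C1C[C@@H]2OC(C)(C)[C@H](OC(C)=O)CC[C@@]2(C)C(OS(=O)(=O)C(F)(F)F)=C1 | intermediate
12 | methyl 3-[(1R,2S,5S)-2-[(1-methoxy-2-methyl-1-oxopropan-2-yl)oxy]-1,5-dimethyl-6-oxocyclohexyl]propanoate (C15 methyl equatorial, trans to the C19 methyl) | O=C1[C@@H](C)CC[C@H](OC(C)(C)C(=O)OC)[C@@]1(C)CCC(=O)OC | intermediate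
13 | C14-methylidene analogue of 12 (C14=CH2 in place of C14=O) | C=C1[C@@H](C)CC[C@H](OC(C)(C)C(=O)OC)[C@@]1(C)CCC(=O)OC | intermediate
14 | ring C/D β-keto ester: trans-fused 2,2-dimethyl-3-oxo-oxepane-4-carboxylic acid methyl ester (C21 epimers and enol) with C19 methyl, (15S) methyl and C14=CH2 | C=C1[C@@H](C)CC[C@@H]2OC(C)(C)C(=O)C(C(=O)OC)C[C@]21C | intermediate (not isolated)
15 | ring C/D ketone: trans-fused 2,2-dimethyloxepan-3-one (C22 ketone) with C19 methyl, equatorial C15 methyl and C14=CH2 | C=C1[C@@H](C)CC[C@@H]2OC(C)(C)C(=O)CC[C@]21C | intermediate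
16 | ethylene ketal (1,3-dioxolane) of 15 at C22 | C=C1[C@@H](C)CC[C@@H]2OC(C)(C)C3(OCCO3)CC[C@]21C | intermediate
17 | C14 spiro-epoxide of 16 (epoxide oxygen axial, trans to the C19 methyl; CH2 equatorial) | C1O[C@]12[C@@H](C)CC[C@@H]3OC(C)(C)C4(OCCO4)CC[C@]32C | intermediate
18 | (14S)-14-vinyl-14-ol (OH axial, trans to the C19 methyl; vinyl equatorial), ring C/D fragment | C=C[C@]1(O)[C@@H](C)CC[C@@H]2OC(C)(C)C3(OCCO3)CC[C@]21C | intermediate
19 | B-(C12-alkyl)-9-borabicyclo[3.3.1]nonane from 18 | C1CC2CCCC(C1)B2CC[C@]1(O)[C@@H](C)CC[C@@H]2OC(C)(C)C3(OCCO3)CC[C@]21C | intermediate (not isolated)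
20 | coupled product: C3 acetate, C10=C11 alkene, C14 tertiary alcohol, C22 dioxolane (configuration of the target at C3, C6, C7, C14, C15, C18, C19) | C1C[C@@H]2OC(C)(C)[C@H](OC(C)=O)CC[C@@]2(C)C(=C1)CC[C@]1(O)[C@@H](C)CC[C@@H]2OC(C)(C)C3(OCCO3)CC[C@]21C | intermediate
21 | C10 alkylborane of 20 (boron α on C10, H α on C11), drawn as the monoalkylborane | B[C@H]1CC[C@@H]2OC(C)(C)[C@H](OC(C)=O)CC[C@@]2(C)[C@@H]1CC[C@]1(O)[C@@H](C)CC[C@@H]2OC(C)(C)C3(OCCO3)CC[C@]21C | intermediate (not isolated)
22 | C10 α-alcohol with H-11 α and the side chain equatorial | O[C@H]1CC[C@@H]2OC(C)(C)[C@H](OC(C)=O)CC[C@@]2(C)[C@@H]1CC[C@]1(O)[C@@H](C)CC[C@@H]2OC(C)(C)C3(OCCO3)CC[C@]21C | intermediate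
23 | C10 ketone | O=C1CC[C@@H]2OC(C)(C)[C@H](OC(C)=O)CC[C@@]2(C)[C@@H]1CC[C@]1(O)[C@@H](C)CC[C@@H]2OC(C)(C)C3(OCCO3)CC[C@]21C | intermediate
24 | C22 ethylene ketal of the target | C=C1CC[C@@H]2OC(C)(C)[C@H](OC(C)=O)CC[C@@]2(C)[C@@H]1CC[C@]1(O)[C@@H](C)CC[C@@H]2OC(C)(C)C3(OCCO3)CC[C@]21C | intermediate
25 | target | C=C1CC[C@@H]2OC(C)(C)[C@H](OC(C)=O)CC[C@@]2(C)[C@@H]1CC[C@]1(O)[C@@H](C)CC[C@@H]2OC(C)(C)C(=O)CC[C@]21C | target

Total step count: 19. Longest linear sequence: 14 steps (1–3, 9–14, 15–19).

**Steps most likely to fail and their fallbacks**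

Step 2: hydride delivery to the C7 oxocarbenium ion may show poor facial selectivity, or the silane may reduce the enone in a conjugate sense. The fallback sets out from 1. Reduction with NaBH4 in EtOH at 0 °C should attack the saturated ketone from the face anti to the angular methyl and give the hydroxy enone F1. A Bargellini-type etherification of F1 (1,1,1-trichloro-2-methylpropan-2-ol, powdered NaOH, THF, 0 °C to rt) would let the alkoxide open the gem-dichloroepoxide at its tertiary carbon, and hydrolysis of the acyl chloride comes back to the route at 4.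

Step 5: the seven-membered closure may lose to intermolecular Claisen condensation, be reversed by methoxide, or suffer base attack on the enol triflate. The fallback sets out from 7. LiOH (1.1 equiv) in THF/H2O at 0 °C should saponify only the unhindered propanoate to the half-acid F2. LiN(i-Pr)2 (2.2 equiv) in THF at −78 to −20 °C would form the carboxylate dianion, whose C4 carbanion acylates C3 to give, after acidification, the β-keto acid F3. Warming to 40 °C should decarboxylate F3 and come back to the route at 9, so step 6 is not needed. This replaces the reversible ester Claisen by acylation of a far more nucleophilic dianion, and no alkoxide-stable β-keto ester has to survive.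

Step 14: attack of the ylide at the neopentyl-type epoxide CH2 may be too slow, so that ylide decomposition wins. The fallback sets out from 16 and avoids the epoxide. Dihydroxylation with OsO4 (cat.) and NMO in acetone/H2O should occur on the same α face and give the diol F4. Selective oxidation of the primary alcohol (TEMPO, PhI(OAc)2, CH2Cl2) would give the α-hydroxy aldehyde F5. Wittig methylenation of F5 (Ph3PCH3Br, KOt-Bu, THF, 0 °C) comes back to the route at 18.

**Further compounds**

F1 | step 2 | (4aS,5S)-5-hydroxy-4a-methyl-4,4a,5,6,7,8-hexahydronaphthalen-2(3H)-one | O[C@H]1CCCC2=CC(=O)CC[C@]12C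
F2 | step 5 | 3-[(1R,6S)-6-[(1-methoxy-2-methyl-1-oxopropan-2-yl)oxy]-1-methyl-2-(trifluoromethylsulfonyloxy)cyclohex-2-en-1-yl]propanoic acid | C1C[C@H](OC(C)(C)C(=O)OC)[C@@](C)(CCC(=O)O)C(OS(=O)(=O)C(F)(F)F)=C1
F3 | step 5 | ring A/B β-keto acid (the 4-carboxylic acid corresponding to 8) | C1C[C@@H]2OC(C)(C)C(=O)C(C(=O)O)C[C@@]2(C)C(OS(=O)(=O)C(F)(F)F)=C1
F4 | step 14 | C14,C13-diol of 16 (tertiary OH axial, CH2OH equatorial) | OC[C@]1(O)[C@@H](C)CC[C@@H]2OC(C)(C)C3(OCCO3)CC[C@]21C
F5 | step 14 | C14-hydroxy C13-aldehyde | O=C[C@]1(O)[C@@H](C)CC[C@@H]2OC(C)(C)C3(OCCO3)CC[C@]21C
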